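**Retrosynthetic overview**

1. The target is epigallocatechin‑3‑O‑gallate‑(4β→6)‑gallocatechin. The end game is global hydrogenolysis (14 benzyl ethers, one aryl bromide), preceded by C2–H formation through ionic reduction of a C2 methyl ketal anti to the C3 gallate, and C3–O formation through α‑face epoxidation of a flav‑2‑ene.
2. The strategy rests on the upper pyran (O1, C2, C3, C4, C4a, C8a). Its C4 is a diarylmethine bonded to C4a of the upper A ring and to C6' of the lower flavan, and it sits beside the oxygenated C3 and the O1‑bearing C2. C3–C4 and O1–C2 are therefore made together by a formal [4+2] between the A‑ring ortho‑quinone methide (O=C8a–C4a=C4) and a B‑ring enamide (C2=C3).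
3. The quinone‑methide precursor is a diarylcarbinol. Its C4–C6' bond comes from addition of 6‑lithio‑8‑bromo‑hexa‑O‑benzylgallocatechin to 2‑allyloxy‑4,6‑dibenzyloxybenzaldehyde; the allyl group is then removed with Pd(0) without acid.
4. Ring order: the three lower rings come intact from (+)‑gallocatechin, the upper A ring from 3,5‑dibenzyloxyphenol, the upper pyran closes in the key step, and the B ring and galloyl group both come from 3,4,5‑tribenzyloxybenzoic acid.

Key step: step 13

**Remarks on the chemistry (assumptions)**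

- Unprimed locants are the upper unit, primed locants the lower unit. α/β are used as in flavan‑3‑ols: the B ring and the C3 oxygen of the upper unit are α, the C4 aryl is β.
- The lower unit carries a C8' bromine through the route. It directs the halogen–metal exchange to C6', blocks the most nucleophilic arene position during the acid steps, and is removed in the final hydrogenolysis.
- The phenol of the aldehyde partner is masked as an allyl ether, because the doubly activated diarylcarbinol would ionise under the acid needed to remove an acetal.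
- The sense of induction of the phosphoric acid on this methide cannot be predicted with confidence. Both enantiomers of TRIP are sold; whichever favours the drawn C4 epimer, as judged from the first run, is taken.
- (+)‑Gallocatechin, 3,5‑bis(benzyloxy)phenol and 3,4,5‑tris(benzyloxy)benzoic acid are taken as purchased.

**Route**

Step 1
Reactants: 1 (+)-gallocatechin
Product: 2 5,7,3',4',5'-penta-O-benzyl-(+)-gallocatechin
Conditions: BnBr (5.5 equiv), K2CO3, DMF, Ar, 0 °C → rt
Reagents that add atoms: benzyl bromide BrCc1ccccc1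
Why: Williamson etherification of the five phenols; carbonate does not deprotonate the secondary 3‑OH and the rapid capping of the 4'‑phenol prevents base‑induced C2 epimerisation, so C2 and C3 are untouched.

Step 2
Reactants: 2 5,7,3',4',5'-penta-O-benzyl-(+)-gallocatechin
Product: 3 3,5,7,3',4',5'-hexa-O-benzyl-(+)-gallocatechin
Conditions: NaH, BnBr, TBAI (cat.), DMF, 0 °C → rt
Reagents that add atoms: benzyl bromide BrCc1ccccc1
Why: Williamson etherification of the remaining secondary alcohol; with every phenol capped no quinone‑methide ring opening can scramble C2.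

Step 3
Reactants: 3 3,5,7,3',4',5'-hexa-O-benzyl-(+)-gallocatechin
Product: 4 8-bromo-3,5,7,3',4',5'-hexa-O-benzyl-(+)-gallocatechin
Conditions: NBS (1.0 equiv), CH2Cl2, −78 → 0 °C
Reagents that add atoms: N-bromosuccinimide O=C1CCC(=O)N1Br
Why: Electrophilic aromatic bromination; in 5,7‑dialkoxyflavans C8 is the more reactive A‑ring position and the trialkoxy B ring is less nucleophilic, so one equivalent should give the 8‑bromide.

Step 4
Reactants: 4 8-bromo-3,5,7,3',4',5'-hexa-O-benzyl-(+)-gallocatechin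
Product: 5 8-bromo-6-iodo-3,5,7,3',4',5'-hexa-O-benzyl-(+)-gallocatechin
Conditions: NIS (1.1 equiv), MeCN–CH2Cl2, 0 °C → rt
Reagents that add atoms: N-iodosuccinimide O=C1CCC(=O)N1I
Why: Electrophilic aromatic iodination at C6, the only remaining A‑ring position, which is flanked by two benzyloxy groups and para to O1.

Step 5
Reactants: 6 3,5-bis(benzyloxy)phenol
Product: 8 2-hydroxy-4,6-bis(benzyloxy)benzaldehyde, via salicyl alcohol 7 (not isolated)
Conditions: MgCl2, Et3N, (CH2O)n, MeCN, reflux; aq HCl work-up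
Reagents that add atoms: paraformaldehyde, as formaldehyde C=O
Why: Magnesium‑phenoxide‑directed ortho‑formylation: hydroxymethylation occurs only ortho to the phenol (the two ortho positions are equivalent) and the salicyl alcohol is oxidised by a second formaldehyde in an Oppenauer‑type hydride transfer.

Step 6
Reactants: 8 2-hydroxy-4,6-bis(benzyloxy)benzaldehyde
Product: 9 2-(allyloxy)-4,6-bis(benzyloxy)benzaldehyde
Conditions: allyl bromide, K2CO3, DMF, 40 °C
Reagents that add atoms: allyl bromide C=CCBr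
Why: Williamson etherification of the hydrogen‑bonded phenol with a reactive allylic halide gives a phenol mask that can later be removed without acid.

Step 7
Reactants: 5 8-bromo-6-iodo-3,5,7,3',4',5'-hexa-O-benzyl-(+)-gallocatechin; 9 2-(allyloxy)-4,6-bis(benzyloxy)benzaldehyde
Product: 11 O-allyl diarylcarbinol, via 6-lithio arene 10 (not isolated)
Conditions: n-BuLi (1.05 equiv), THF, −78 °C, 15 min; then 9, −78 → −40 °C; sat. aq NH4Cl
Reagents that add atoms: none
Why: Iodine–lithium exchange is far faster than bromine–lithium exchange, so only C6' is metallated, and the aryllithium adds 1,2 to the aldehyde; the carbinol carbon forms as both epimers, which is immaterial because it becomes planar in step 13.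

Step 8
Reactants: 11 O-allyl diarylcarbinol
Product: 12 (2-hydroxy-4,6-dibenzyloxyphenyl)(8-bromo-hexa-O-benzylgallocatechin-6-yl)methanol
Conditions: Pd(PPh3)4 (5 mol%), morpholine, THF, rt; Et3N-deactivated silica, used at once
Reagents that add atoms: none
Why: Tsuji–Trost deallylation: Pd(0) ionises the aryl allyl ether and morpholine traps the π‑allyl complex, under neutral to basic conditions that leave the acid‑labile carbinol, the benzyl ethers and the hindered electron‑rich aryl bromide alone.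

Step 9
Reactants: 13 3,4,5-tris(benzyloxy)benzoic acid
Product: 14 3,4,5-tris(benzyloxy)benzoyl chloride
Conditions: (COCl)2, DMF (cat.), CH2Cl2, 0 °C → rt
Reagents that add atoms: oxalyl chloride O=C(Cl)C(Cl)=O
Why: Acid chloride formation through the Vilsmeier‑type chloroiminium catalyst, which benzyl ethers tolerate.

Step 10
Reactants: 14 3,4,5-tris(benzyloxy)benzoyl chloride
Product: 15 3',4',5'-tris(benzyloxy)acetophenone
Conditions: MeMgBr (1.05 equiv), Fe(acac)3 (3 mol%), THF, −78 °C
Reagents that add atoms: methylmagnesium bromide C[Mg]Br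
Why: Iron‑catalysed acylation of a Grignard reagent by an acid chloride, which is much faster than addition to the product ketone and so stops at the methyl ketone.

Step 11
Reactants: 15 3',4',5'-tris(benzyloxy)acetophenone
Product: 16 3',4',5'-tris(benzyloxy)acetophenone oxime
Conditions: NH2OH·HCl, NaOAc, EtOH–THF, 70 °C
Reagents that add atoms: hydroxylamine hydrochloride NO.Cl
Why: Buffered oxime condensation of an aryl methyl ketone; the oxime geometry does not matter for the next step.

Step 12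
Reactants: 16 3',4',5'-tris(benzyloxy)acetophenone oxime
Product: 18 N-[1-(3,4,5-tribenzyloxyphenyl)vinyl]acetamide, via oxime acetate 17 (not isolated)
Conditions: Fe powder, Ac2O, AcOH, toluene, 70 °C
Reagents that add atoms: acetic anhydride CC(=O)OC(C)=O
Why: Reductive acylation of a ketoxime: O‑acetylation, N–O cleavage by iron(0), then N‑acetylation and tautomerisation to the 1‑arylvinyl enamide.

Step 13
Reactants: 12 (2-hydroxy-4,6-dibenzyloxyphenyl)(8-bromo-hexa-O-benzylgallocatechin-6-yl)methanol; 18 N-[1-(3,4,5-tribenzyloxyphenyl)vinyl]acetamide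
Product: 21 (4R)-flav-2-ene carrying the lower unit at C4, via ortho-quinone methide 19 (not isolated), via 2-acetamidochroman 20 (not isolated)
Conditions: TRIP (10 mol%, the enantiomer chosen for 4R), 18 (1.5 equiv), 4 Å MS, CH2Cl2, −20 °C → rt; then 40 °C until 20 is consumed; Et3N quench
Reagents that add atoms: none
Why: The phosphoric acid ionises the benzylic C4–OH of 12 to the A‑ring ortho‑quinone methide 19 (O=C8a, C4a=C4), which stays hydrogen‑bonded to the phosphate while the same phosphate binds the enamide N–H; the enamide CH2 adds to the methide carbon (C3–C4), the phenol oxygen adds to the resulting N‑acyliminium carbon (O1–C2) to give ketal 20, and 20 loses acetamide under the same acid, helped by the 2‑aryl group, to leave the C2=C3 enol ether of 21. The closest known reaction is the chiral‑phosphoric‑acid‑catalysed formal [4+2] of enamides or 1,3‑dicarbonyls with ortho‑hydroxybenzhydrols, which gives 4‑aryl‑4H‑chromenes. The one new ring, the upper pyran, closes by 6‑exo‑trig attack of O1 on the iminium carbon after the intermolecular Michael‑type C–C bond formation. The one new stereocentre, C4, is set under catalyst control in the C–C bond‑forming step, because the lower‑unit stereocentres C2' and C3' lie five bonds away and cannot bias the methide faces themselves. The step needs face selectivity at C4 and a single mode of ionisation: only the A‑ring phenol is free, so only one quinone methide can form, the enamide polarity fixes C3 as the carbon bonded to C4, and the C8' bromine together with excess enamide keeps the methide from alkylating the lower A ring of a second molecule.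

Step 14
Reactants: 21 (4R)-flav-2-ene carrying the lower unit at C4
Product: 23 C2 methyl ketal 3α-ol, via 2,3-epoxide 22 (not isolated)
Conditions: DMDO (1.2 equiv, acetone), CH2Cl2, −40 °C; then MeOH, −40 → 0 °C
Reagents that add atoms: dimethyldioxirane CC1(C)OO1; methanol CO
Why: Glycal‑type epoxidation–solvolysis: the dioxirane attacks the electron‑rich C2=C3 enol ether on the face opposite the pseudo‑axial C4 aryl, which sets C3–O trans to C4, and methanol opens the labile 2‑aryl epoxide at C2 to a ketal whose configuration is of no consequence.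

Step 15
Reactants: 23 C2 methyl ketal 3α-ol; 14 3,4,5-tris(benzyloxy)benzoyl chloride
Product: 24 C2 methyl ketal 3-O-(tri-O-benzylgalloyl) ester
Conditions: 14 (3 equiv), DMAP, pyridine, CH2Cl2, rt → 40 °C
Reagents that add atoms: none
Why: DMAP‑catalysed acylation of the only free hydroxyl; the basic medium leaves the ketal and the interflavan bond alone and C3 keeps its configuration.

Step 16
Reactants: 24 C2 methyl ketal 3-O-(tri-O-benzylgalloyl) ester
Product: 26 per-O-benzyl 8'-bromo dimer gallate, via C2 oxocarbenium ion 25 (not isolated)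
Conditions: Et3SiH (5 equiv), BF3·OEt2 (2 equiv), CH2Cl2, −78 → −40 °C; Et3N then aq NaHCO3
Reagents that add atoms: none
Why: Ionic hydrogenation of the ketal: BF3 removes methoxide to give the 2‑aryl oxocarbenium ion 25, the neighbouring C3 galloyl carbonyl bridges its α face as an acyloxonium, and Et3SiH delivers hydride to C2 from the β face, anti to the ester, which places the B ring cis to the C3 ester (2,3‑cis) with 3,4‑trans unchanged.

Step 17
Reactants: 26 per-O-benzyl 8'-bromo dimer gallate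
Product: 27 CNP0271447.2, epigallocatechin-3-O-gallate-(4β→6)-gallocatechin
Conditions: H2 (1 atm), Pd(OH)2/C, Et3N (2 equiv), THF–MeOH–H2O, rt; filter under Ar, acidify with AcOH, Sephadex LH-20
Reagents that add atoms: none
Why: Catalytic hydrogenolysis cleaves the fourteen benzyl ethers and the aryl C–Br bond (amine buffers the HBr) while the gallate ester, the cyclic benzylic ethers, the interflavan bond and all five stereocentres are untouched.

**Compound list**

1 | (+)-gallocatechin, (2R,3S) | O[C@H]1Cc2c(O)cc(O)cc2O[C@@H]1c1cc(O)c(O)c(O)c1 | starting material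
2 | 5,7,3',4',5'-penta-O-benzyl-(+)-gallocatechin | O[C@H]1Cc2c(OCc4ccccc4)cc(OCc4ccccc4)cc2O[C@@H]1c5cc(OCc4ccccc4)c(OCc4ccccc4)c(OCc4ccccc4)c5 | intermediate
3 | 3,5,7,3',4',5'-hexa-O-benzyl-(+)-gallocatechin | O(Cc4ccccc4)[C@H]1Cc2c(OCc4ccccc4)cc(OCc4ccccc4)cc2O[C@@H]1c5cc(OCc4ccccc4)c(OCc4ccccc4)c(OCc4ccccc4)c5 | intermediate
4 | 8-bromo-hexa-O-benzyl-(+)-gallocatechin | O(Cc4ccccc4)[C@H]1Cc2c(OCc4ccccc4)cc(OCc4ccccc4)c(Br)c2O[C@@H]1c5cc(OCc4ccccc4)c(OCc4ccccc4)c(OCc4ccccc4)c5 | intermediate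
5 | 8-bromo-6-iodo-hexa-O-benzyl-(+)-gallocatechin | O(Cc4ccccc4)[C@H]1Cc2c(OCc4ccccc4)c(I)c(OCc4ccccc4)c(Br)c2O[C@@H]1c5cc(OCc4ccccc4)c(OCc4ccccc4)c(OCc4ccccc4)c5 | intermediate
6 | 3,5-bis(benzyloxy)phenol | Oc1cc(OCc2ccccc2)cc(OCc2ccccc2)c1 | starting material
7 | 2-(hydroxymethyl)-3,5-bis(benzyloxy)phenol (salicyl alcohol, as its magnesium phenoxide in the flask) | OCc1c(O)cc(OCc2ccccc2)cc1OCc2ccccc2 | intermediate
8 | 2-hydroxy-4,6-bis(benzyloxy)benzaldehyde | O=Cc1c(O)cc(OCc2ccccc2)cc1OCc2ccccc2 | intermediate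
9 | 2-(allyloxy)-4,6-bis(benzyloxy)benzaldehyde | O=Cc1c(OCC=C)cc(OCc2ccccc2)cc1OCc2ccccc2 | intermediate
10 | 8-bromo-6-lithio-hexa-O-benzyl-(+)-gallocatechin | O(Cc4ccccc4)[C@H]1Cc2c(OCc4ccccc4)c([Li])c(OCc4ccccc4)c(Br)c2O[C@@H]1c5cc(OCc4ccccc4)c(OCc4ccccc4)c(OCc4ccccc4)c5 | intermediate
11 | (2-allyloxy-4,6-dibenzyloxyphenyl)(8-bromo-hexa-O-benzylgallocatechin-6-yl)methanol, both carbinol epimers | OC(c1c(OCC=C)cc(OCc4ccccc4)cc1OCc4ccccc4)c5c(OCc4ccccc4)c(Br)c6c(c5OCc4ccccc4)C[C@H](OCc4ccccc4)[C@@H](c5cc(OCc4ccccc4)c(OCc4ccccc4)c(OCc4ccccc4)c5)O6 | intermediate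
12 | (2-hydroxy-4,6-dibenzyloxyphenyl)(8-bromo-hexa-O-benzylgallocatechin-6-yl)methanol, both carbinol epimers | OC(c1c(O)cc(OCc4ccccc4)cc1OCc4ccccc4)c5c(OCc4ccccc4)c(Br)c6c(c5OCc4ccccc4)C[C@H](OCc4ccccc4)[C@@H](c5cc(OCc4ccccc4)c(OCc4ccccc4)c(OCc4ccccc4)c5)O6 | intermediate
13 | 3,4,5-tris(benzyloxy)benzoic acid | OC(=O)c1cc(OCc2ccccc2)c(OCc2ccccc2)c(OCc2ccccc2)c1 | starting material
14 | 3,4,5-tris(benzyloxy)benzoyl chloride | ClC(=O)c1cc(OCc2ccccc2)c(OCc2ccccc2)c(OCc2ccccc2)c1 | intermediate
15 | 3',4',5'-tris(benzyloxy)acetophenone | CC(=O)c1cc(OCc2ccccc2)c(OCc2ccccc2)c(OCc2ccccc2)c1 | intermediate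
16 | 3',4',5'-tris(benzyloxy)acetophenone oxime | CC(=NO)c1cc(OCc2ccccc2)c(OCc2ccccc2)c(OCc2ccccc2)c1 | intermediate
17 | 3',4',5'-tris(benzyloxy)acetophenone O-acetyl oxime | CC(=NOC(C)=O)c1cc(OCc2ccccc2)c(OCc2ccccc2)c(OCc2ccccc2)c1 | intermediate
18 | N-[1-(3,4,5-tribenzyloxyphenyl)vinyl]acetamide | C=C(NC(C)=O)c1cc(OCc2ccccc2)c(OCc2ccccc2)c(OCc2ccccc2)c1 | intermediate
19 | A-ring ortho-quinone methide, 3,5-dibenzyloxy-6-[(lower unit-6-yl)methylidene]cyclohexa-2,4-dienone | O=C1C=C(OCc4ccccc4)C=C(OCc4ccccc4)C1=Cc5c(OCc4ccccc4)c(Br)c6c(c5OCc4ccccc4)C[C@H](OCc4ccccc4)[C@@H](c5cc(OCc4ccccc4)c(OCc4ccccc4)c(OCc4ccccc4)c5)O6 | intermediate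
20 | (4R)-2-acetamido-2-(3,4,5-tribenzyloxyphenyl)-5,7-dibenzyloxy-4-(lower unit-6-yl)chroman, C2 epimers | CC(=O)NC1(c7cc(OCc4ccccc4)c(OCc4ccccc4)c(OCc4ccccc4)c7)C[C@@H](c5c(OCc4ccccc4)c(Br)c6c(c5OCc4ccccc4)C[C@H](OCc4ccccc4)[C@@H](c5cc(OCc4ccccc4)c(OCc4ccccc4)c(OCc4ccccc4)c5)O6)c3c(OCc4ccccc4)cc(OCc4ccccc4)cc3O1 | intermediate
21 | (4R)-5,7-dibenzyloxy-2-(3,4,5-tribenzyloxyphenyl)-4-(8-bromo-hexa-O-benzylgallocatechin-6-yl)-4H-chromene | C1(c7cc(OCc4ccccc4)c(OCc4ccccc4)c(OCc4ccccc4)c7)=C[C@@H](c5c(OCc4ccccc4)c(Br)c6c(c5OCc4ccccc4)C[C@H](OCc4ccccc4)[C@@H](c5cc(OCc4ccccc4)c(OCc4ccccc4)c(OCc4ccccc4)c5)O6)c3c(OCc4ccccc4)cc(OCc4ccccc4)cc3O1 | intermediate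
22 | 2α,3α-epoxide of 21 (oxygen anti to the C4 aryl) | O1[C@@H]2[C@@H](c5c(OCc4ccccc4)c(Br)c6c(c5OCc4ccccc4)C[C@H](OCc4ccccc4)[C@@H](c5cc(OCc4ccccc4)c(OCc4ccccc4)c(OCc4ccccc4)c5)O6)c3c(OCc4ccccc4)cc(OCc4ccccc4)cc3O[C@]12c7cc(OCc4ccccc4)c(OCc4ccccc4)c(OCc4ccccc4)c7 | intermediate
23 | (3R,4R)-2-methoxy-2-aryl-4-(lower unit-6-yl)chroman-3-ol, 3α-OH trans to the 4β aryl, C2 anomers | O[C@@H]1[C@@H](c5c(OCc4ccccc4)c(Br)c6c(c5OCc4ccccc4)C[C@H](OCc4ccccc4)[C@@H](c5cc(OCc4ccccc4)c(OCc4ccccc4)c(OCc4ccccc4)c5)O6)c3c(OCc4ccccc4)cc(OCc4ccccc4)cc3OC1(OC)c7cc(OCc4ccccc4)c(OCc4ccccc4)c(OCc4ccccc4)c7 | intermediate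
24 | 3-O-(3,4,5-tribenzyloxybenzoyl) ester of 23, C2 anomers | O=C(O[C@@H]1[C@@H](c5c(OCc4ccccc4)c(Br)c6c(c5OCc4ccccc4)C[C@H](OCc4ccccc4)[C@@H](c5cc(OCc4ccccc4)c(OCc4ccccc4)c(OCc4ccccc4)c5)O6)c3c(OCc4ccccc4)cc(OCc4ccccc4)cc3OC1(OC)c7cc(OCc4ccccc4)c(OCc4ccccc4)c(OCc4ccccc4)c7)c8cc(OCc4ccccc4)c(OCc4ccccc4)c(OCc4ccccc4)c8 | intermediate
25 | C2 oxocarbenium ion of 24 (in equilibrium with the C3 acyloxonium), methoxytrifluoroborate salt | O=C(O[C@@H]1[C@@H](c5c(OCc4ccccc4)c(Br)c6c(c5OCc4ccccc4)C[C@H](OCc4ccccc4)[C@@H](c5cc(OCc4ccccc4)c(OCc4ccccc4)c(OCc4ccccc4)c5)O6)c3c(OCc4ccccc4)cc(OCc4ccccc4)cc3[O+]=C1c7cc(OCc4ccccc4)c(OCc4ccccc4)c(OCc4ccccc4)c7)c8cc(OCc4ccccc4)c(OCc4ccccc4)c(OCc4ccccc4)c8.CO[B-](F)(F)F | intermediate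
26 | (2R,3R,4R)-penta-O-benzyl-epigallocatechin-3-O-(tri-O-benzylgallate)-(4β→6)-8-bromo-hexa-O-benzyl-(2R,3S)-gallocatechin | O=C(O[C@@H]1[C@@H](c5c(OCc4ccccc4)c(Br)c6c(c5OCc4ccccc4)C[C@H](OCc4ccccc4)[C@@H](c5cc(OCc4ccccc4)c(OCc4ccccc4)c(OCc4ccccc4)c5)O6)c3c(OCc4ccccc4)cc(OCc4ccccc4)cc3O[C@@H]1c7cc(OCc4ccccc4)c(OCc4ccccc4)c(OCc4ccccc4)c7)c8cc(OCc4ccccc4)c(OCc4ccccc4)c(OCc4ccccc4)c8 | intermediate
27 | CNP0271447.2, (2R,3R,4S)-epigallocatechin-3-O-gallate-(4β→6)-(2R,3S)-gallocatechin | O=C(O[C@@H]1[C@@H](c2c(O)cc3c(c2O)C[C@H](O)[C@@H](c2cc(O)c(O)c(O)c2)O3)c2c(O)cc(O)cc2O[C@@H]1c1cc(O)c(O)c(O)c1)c1cc(O)c(O)c(O)c1 | target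

**Step count**

Total: 17 steps. Longest linear sequence: 11 steps (1, 2, 3, 4, 7, 8, 13, 14, 15, 16, 17) from (+)-gallocatechin.

**Steps most likely to fail, with fallbacks**

Step 13. Three processes may defeat it. The methide is stabilised by two trioxygenated rings, so C–C bond formation with the enamide may be slow or reversible. The catalyst pocket must hold a 2,6‑disubstituted aryl group, so face discrimination at C4 may be weak. Acid may also ipso‑protonate the lower A ring of the product and expel it as a flavylium ion, which would erode the C4 purity on re‑addition.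
The fallback sets out from 8, 15 and 5 and comes back at 21. Acid‑mediated aldol condensation and cyclodehydration of 8 with 15 (HBF4·OEt2, AcOH, rt) should give 5,7‑bis(benzyloxy)‑2‑(3,4,5‑tribenzyloxyphenyl)chromenylium tetrafluoroborate F1. The aryllithium 10, regenerated from 5 as in step 7, is then added to a suspension of F1 in THF at −78 °C. Organometallic addition to a flavylium salt goes to C4 when C2 carries the aryl group, so this should give 21 together with its C4 epimer F2. The two are diastereomers because the lower unit is chiral, and they are separated by chromatography. This gives up catalyst control at C4 in exchange for an irreversible C4–C6' bond formation between a strong nucleophile and a cation.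

Step 16. Hydride may arrive on the α face because the β face carries the C4 aryl in a 1,3 relation to C2, which would give the 2,3‑trans flavan. The oxocarbenium ion may also lose the C3 proton to an enol ester, and the Lewis acid may ionise the interflavan bond.
The fallback sets out from 4 and 14 and comes back at 26, taking C2 and C3 from the chiral pool. (−)-Epigallocatechin F3 is perbenzylated on its phenols (BnBr, K2CO3, DMF) to the penta‑O‑benzyl ether F4. Benzylic oxidation with DDQ in the presence of 2‑ethoxyethanol (CH2Cl2, rt) gives the 4β‑(2‑ethoxyethoxy) ether F5. TMSOTf‑catalysed condensation of F5 with an excess of 4 (CH2Cl2, −78 °C) should join C4 to C6', since C8' is blocked, with attack anti to the C3 substituent, to give the 3,4‑trans dimer with a free 3‑OH, F6. Galloylation of F6 with 14 (DMAP, pyridine) gives 26.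

Step 14. The dioxirane may oxidise the electron‑rich rings or benzylic C–H bonds in competition with the enol ether, and the 2‑aryl epoxide may rearrange by hydride shift to the chroman‑3‑one before methanol traps it.
The fallback sets out from 21 and comes back at 23. Catalytic osmylation (OsO4, NMO, acetone–H2O, rt), which touches only the enol ether and adds anti to the C4 aryl, should give the cis‑2,3‑diol hemiketal F7 without passing through an epoxide. Mild ketalisation of F7 (PPTS, MeOH, rt) gives 23.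

**Further compounds**

F1 | step 13 | 5,7-bis(benzyloxy)-2-(3,4,5-tribenzyloxyphenyl)chromenylium tetrafluoroborate | c1(-c7cc(OCc4ccccc4)c(OCc4ccccc4)c(OCc4ccccc4)c7)ccc2c(OCc4ccccc4)cc(OCc4ccccc4)cc2[o+]1.F[B-](F)(F)F
F2 | step 13 | (4S)-epimer of 21 | C1(c7cc(OCc4ccccc4)c(OCc4ccccc4)c(OCc4ccccc4)c7)=C[C@H](c5c(OCc4ccccc4)c(Br)c6c(c5OCc4ccccc4)C[C@H](OCc4ccccc4)[C@@H](c5cc(OCc4ccccc4)c(OCc4ccccc4)c(OCc4ccccc4)c5)O6)c3c(OCc4ccccc4)cc(OCc4ccccc4)cc3O1
F3 | step 16 | (−)-epigallocatechin, (2R,3R), purchased | O[C@@H]1Cc2c(O)cc(O)cc2O[C@@H]1c1cc(O)c(O)c(O)c1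
F4 | step 16 | 5,7,3',4',5'-penta-O-benzyl-(−)-epigallocatechin | O[C@@H]1Cc2c(OCc4ccccc4)cc(OCc4ccccc4)cc2O[C@@H]1c5cc(OCc4ccccc4)c(OCc4ccccc4)c(OCc4ccccc4)c5
F5 | step 16 | 4β-(2-ethoxyethoxy)-penta-O-benzyl-(−)-epigallocatechin | O[C@@H]1[C@@H](OCCOCC)c2c(OCc4ccccc4)cc(OCc4ccccc4)cc2O[C@@H]1c5cc(OCc4ccccc4)c(OCc4ccccc4)c(OCc4ccccc4)c5
F6 | step 16 | penta-O-benzyl-epigallocatechin-(4β→6)-8-bromo-hexa-O-benzylgallocatechin, free 3-OH | O[C@@H]1[C@@H](c5c(OCc4ccccc4)c(Br)c6c(c5OCc4ccccc4)C[C@H](OCc4ccccc4)[C@@H](c5cc(OCc4ccccc4)c(OCc4ccccc4)c(OCc4ccccc4)c5)O6)c3c(OCc4ccccc4)cc(OCc4ccccc4)cc3O[C@@H]1c7cc(OCc4ccccc4)c(OCc4ccccc4)c(OCc4ccccc4)c7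
F7 | step 14 | 2α,3α-dihydroxy hemiketal from 21 (cis-diol anti to the C4 aryl) | O[C@@H]1[C@@H](c5c(OCc4ccccc4)c(Br)c6c(c5OCc4ccccc4)C[C@H](OCc4ccccc4)[C@@H](c5cc(OCc4ccccc4)c(OCc4ccccc4)c(OCc4ccccc4)c5)O6)c3c(OCc4ccccc4)cc(OCc4ccccc4)cc3O[C@@]1(O)c7cc(OCc4ccccc4)c(OCc4ccccc4)c(OCc4ccccc4)c7
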